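Ring A is disconnected at the C1'–C2', C3'–C4' and C1'–C6' bonds: a cyclobutenone that already carries the finished chromanone (ring B) is joined to a methyl-bearing siloxyalkyne. One thermal cascade closes ring A and exploits its alternating pattern of oxygen (C1', C3', C5') and carbon (C2', C4', C6') substituents, delivering the three oxygens as free phenol (C1'), silyl ether (C3') and isopropyl ether (C5') and leaving C4' as C–H for the late acylation. The precursor is a racemic 3-isopropoxycyclobut-2-enone whose sp3 carbon carries, through one CH2 group, the isopropyl-protected ring B.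

Key step: step 10

Remarks on the chemistry:
- Locants: ring A carries primed locants, C1' (OMe), C2' (Me), C3' (OH), C4' (isobutyryl), C5' (OH), C6' (bridging CH2); ring B uses the unprimed chromanone locants (O1, C2 to C8a).
- All three ethers to be cleaved at the end (on C5 and C7 of ring B and on C5' of ring A) are isopropyl. BCl3 cleaves isopropyl aryl ethers at low temperature without help from a neighbouring carbonyl. The C1' methyl ether, flanked by two ortho substituents, is itself a methyl ether of the kind that BCl3 attacks on longer exposure, so the groups to be removed must be much more labile than an ethyl or benzyl ether.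
- Ring B is built from a phenol whose only free hydroxyl is the future O1. Closing an enone onto unprotected methylphloroglucinol could give both the 6-methyl and the 8-methyl chromanone.
- The propanoic acid side chain is attached to C8 by cross-coupling. A malonate-type adduct next to a free C7 hydroxyl would lactonise, and its acidic C–H would be alkylated during phenol protection.
- The target has no stereocentre; the stereocentres of the cyclobutenone and of two cascade intermediates are racemic and vanish.
- Assumption: (3-ethoxy-3-oxopropyl)zinc bromide (THF solution), propyne and anhydrous tert-butyl hydroperoxide are purchased.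

Step 1
Reactants: 1 2-methylresorcinol
Product: 2 1,3-diisopropoxy-2-methylbenzene
Conditions: 2-bromopropane, K2CO3, DMF, 70 °C
Reagents that add atoms: 2-bromopropane, CC(C)Br
Why: Williamson etherification of both phenols with a secondary bromide and K2CO3 in DMF is routine, and isopropyl ethers are chosen because they withstand every later step yet are removed by BCl3 under conditions that spare a methyl ether.

Step 2
Reactants: 2 1,3-diisopropoxy-2-methylbenzene
Product: 4 3,5-diisopropoxy-4-methylphenol, via aryl boronate 3 (not isolated)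
Conditions: B2pin2, [Ir(OMe)(cod)]2 (cat.), 4,4'-di-tert-butyl-2,2'-bipyridine (cat.), THF, 80 °C; then aq. NaOH, 30% H2O2, 0 °C to rt
Reagents that add atoms: hydrogen peroxide, OO; bis(pinacolato)diboron, CC1(C)OB(OC1(C)C)B1OC(C)(C)C(C)(C)O1 (boron of 3 only)
Why: Iridium-catalysed aromatic C–H borylation is sterically controlled and can reach only the ring hydrogen para to the methyl group, the one without an ortho substituent, and alkaline peroxide oxidation of the C–B bond then gives the phenol whose single free hydroxyl is the future ring oxygen O1.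

Step 3
Reactants: 4 3,5-diisopropoxy-4-methylphenol; 5 3-methylbut-2-enoic acid
Product: 7 5,7-diisopropoxy-2,2,6-trimethylchroman-4-one, via aryl enone 6 (not isolated)
Conditions: ZnCl2, POCl3, rt
Reagents that add atoms: none
Why: Friedel–Crafts acylation at either of the two equivalent carbons ortho to the free hydroxyl, followed by intramolecular oxa-Michael addition (6-endo-trig) of that hydroxyl, the only one available, should give the 2,2-dimethylchroman-4-one as a single regioisomer with methyl at C6 and hydrogen at C8.

Step 4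
Reactants: 7 5,7-diisopropoxy-2,2,6-trimethylchroman-4-one
Product: 8 8-bromo-5,7-diisopropoxy-2,2,6-trimethylchroman-4-one
Conditions: NBS, MeCN, 0 °C to rt
Reagents that add atoms: N-bromosuccinimide, O=C1CCC(=O)N1Br
Why: Electrophilic aromatic bromination with NBS in acetonitrile takes the only remaining ring hydrogen, at C8, which is activated by its ortho and para oxygen substituents.

Step 5
Reactants: 8 8-bromo-5,7-diisopropoxy-2,2,6-trimethylchroman-4-one; 9 (3-ethoxy-3-oxopropyl)zinc bromide, BrZnCH2CH2CO2Et
Product: 10 ethyl 3-(5,7-diisopropoxy-2,2,6-trimethyl-4-oxochroman-8-yl)propanoate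
Conditions: Pd(OAc)2 (cat.), SPhos (cat.), THF, 50 °C
Reagents that add atoms: none
Why: Negishi coupling of the hindered, electron-rich aryl bromide with the primary ester-bearing alkylzinc bromide under a bulky biarylphosphine ligand forms the C8–CH2 bond, the chromanone ketone being inert to the organozinc.

Step 6
Reactants: 10 ethyl 3-(5,7-diisopropoxy-2,2,6-trimethyl-4-oxochroman-8-yl)propanoate
Product: 11 3-(5,7-diisopropoxy-2,2,6-trimethyl-4-oxochroman-8-yl)propanoic acid
Conditions: LiOH, THF/H2O, rt; then aq. HCl
Reagents that add atoms: lithium hydroxide, [Li+].[OH-]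
Why: Saponification of the ethyl ester followed by acidification gives the carboxylic acid, and the fully etherified 2,2-dimethylchromanone is stable to LiOH at room temperature.

Step 7
Reactants: 12 trichloroethylene
Product: 15 isopropoxyacetylene, via dichlorovinyl ether 13 (not isolated), via lithium alkynide 14 (not isolated)
Conditions: i-PrOH, KH, THF, 0 °C to rt; then n-BuLi, −78 to −40 °C; then H2O; pentane extraction, kept as a dried solution
Reagents that add atoms: 2-propanol, CC(C)O; n-butyllithium, [Li]CCCC (lithium of 14 only)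
Why: Potassium isopropoxide converts trichloroethylene by an elimination–addition sequence into the (E)-dichlorovinyl ether, n-BuLi then effects elimination and chlorine–lithium exchange to the lithium alkoxyacetylide, and protonation releases the ynol ether, an established one-pot route to alkoxyacetylenes.

Step 8
Reactants: 11 3-(5,7-diisopropoxy-2,2,6-trimethyl-4-oxochroman-8-yl)propanoic acid; 15 isopropoxyacetylene
Product: 18 racemic 5,7-diisopropoxy-8-[(2-isopropoxy-4-oxocyclobut-2-en-1-yl)methyl]-2,2,6-trimethylchroman-4-one, via acid chloride 16 (not isolated), via alkylketene 17 (not isolated)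
Conditions: (COCl)2, DMF (cat.), CH2Cl2, 0 °C to rt, evaporate; then 15 (excess), Et3N, Et2O, 0 °C to rt, slow addition of 16
Reagents that add atoms: oxalyl chloride, O=C(Cl)C(Cl)=O (chlorine of 16 only)
Why: Dehydrochlorination of the acid chloride by Et3N generates the monoalkylketene in the presence of excess ynol ether, and the ketene–alkoxyalkyne [2+2] cycloaddition, in which the nucleophilic unsubstituted alkyne carbon bonds to the ketene carbonyl carbon, should give the 3-alkoxy-4-substituted cyclobutenone as a racemate whose stereocentre is erased in step 10.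

Step 9
Reactants: 19 propyne
Product: 22 triisopropyl(prop-1-yn-1-yloxy)silane, via propynyllithium 20 (not isolated), via lithium ynolate 21 (not isolated)
Conditions: n-BuLi, THF, −78 °C; then t-BuOOH, LiN(SiMe3)2, THF, −78 to 0 °C; then i-Pr3SiOTf, −78 °C to rt
Reagents that add atoms: tert-butyl hydroperoxide, CC(C)(C)OO; triisopropylsilyl trifluoromethanesulfonate, CC(C)[Si](C(C)C)(C(C)C)OS(=O)(=O)C(F)(F)F; n-butyllithium, [Li]CCCC (lithium of 20 and 21 only)
Why: Electrophilic oxygen transfer from lithium tert-butyl peroxide to the lithium acetylide gives the lithium ynolate, which the bulky silyl triflate traps on oxygen and not on carbon, a known preparation of siloxyalkynes.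

Step 10
Reactants: 18 racemic 5,7-diisopropoxy-8-[(2-isopropoxy-4-oxocyclobut-2-en-1-yl)methyl]-2,2,6-trimethylchroman-4-one; 22 triisopropyl(prop-1-yn-1-yloxy)silane
Product: 27 8-[2-hydroxy-6-isopropoxy-3-methyl-4-(triisopropylsilyloxy)benzyl]-5,7-diisopropoxy-2,2,6-trimethylchroman-4-one, via vinylketene 23 (not isolated), via vinylcyclobutenone 24 (not isolated), via dienylketene 25 (not isolated), via cyclohexadienone 26 (not isolated)
Conditions: toluene, 110–140 °C, sealed tube, 22 in excess
Reagents that add atoms: none
Why: Heat opens the four-membered ring of 18 in a 4π-electrocyclic step to vinylketene 23, whose ketene C=C adds the siloxyalkyne in a [2+2] cycloaddition (C1'–C2' and C3'–C4' bonds) to give 24, and a second 4π opening to dienylketene 25 is followed by 6π-electrocyclisation (C1'–C6' bond) to 26 and tautomerisation to phenol 27. The closest known reaction type is the Danheiser benzannulation of cyclobutenones with siloxyalkynes; a 3-alkoxycyclobutenone, being a vinylogous ester, is a less common vinylketene source and is expected to need the upper part of the temperature range. Ring A is closed by the thermally allowed disrotatory 6π-electrocyclisation of the (3E)-dienylketene, the four-membered ring formed before it being only a transient relay. No stereocentre is created, since the racemic centre of 18 and those of 24 and 26 vanish on aromatisation, and alkene geometry is not critical because the ring openings are reversible and only the cyclisable isomer is drained. The step needs regiocontrol in the [2+2] event, which the polarity of the ynol ether supplies (its nucleophilic methyl-bearing carbon bonds to the electrophilic ketene carbon, placing methyl at C2' and silyloxy at C3'), and chemoselectivity for the ketene, which is secured because ring B has no free hydroxyl and the alkyne is in excess. The ketene carbon becomes C1' with a free hydroxyl, the alkoxy-bearing carbon of the cyclobutenone becomes C5', its CH becomes C4' and its sp3 carbon becomes C6'.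

Step 11
Reactants: 27 8-[2-hydroxy-6-isopropoxy-3-methyl-4-(triisopropylsilyloxy)benzyl]-5,7-diisopropoxy-2,2,6-trimethylchroman-4-one
Product: 28 5,7-diisopropoxy-8-[6-isopropoxy-2-methoxy-3-methyl-4-(triisopropylsilyloxy)benzyl]-2,2,6-trimethylchroman-4-one
Conditions: MeI, K2CO3, acetone, 45 °C
Reagents that add atoms: iodomethane, CI
Why: Williamson O-methylation of the only free phenol (on C1') fixes the methyl ether of the target, and the aryl triisopropylsilyl ether and the alkyl ethers tolerate K2CO3 in dry acetone.

Step 12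
Reactants: 28 5,7-diisopropoxy-8-[6-isopropoxy-2-methoxy-3-methyl-4-(triisopropylsilyloxy)benzyl]-2,2,6-trimethylchroman-4-one
Product: 29 8-(4-hydroxy-6-isopropoxy-2-methoxy-3-methylbenzyl)-5,7-diisopropoxy-2,2,6-trimethylchroman-4-one
Conditions: n-Bu4NF, AcOH, THF, 0 °C
Reagents that add atoms: none
Why: Fluoride-induced desilylation, buffered with acetic acid, cleaves the Si–O bond selectively and frees the C3' phenol without touching the alkyl ethers or the ketone.

Step 13
Reactants: 29 8-(4-hydroxy-6-isopropoxy-2-methoxy-3-methylbenzyl)-5,7-diisopropoxy-2,2,6-trimethylchroman-4-one; 30 isobutyryl chloride (2-methylpropanoyl chloride)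
Product: 31 8-[4-hydroxy-6-isopropoxy-2-methoxy-3-methyl-5-(2-methylpropanoyl)benzyl]-5,7-diisopropoxy-2,2,6-trimethylchroman-4-one
Conditions: TiCl4, CH2Cl2, −78 to −20 °C
Reagents that add atoms: none
Why: Titanium-mediated Friedel–Crafts acylation of the phenol can only take place at C4', the last unsubstituted ring carbon, which is ortho to the free hydroxyl and to the isopropoxy group and para to the methoxy group, and any isopropyl ether loosened by TiCl4 is of no consequence because step 14 removes all three.

Step 14
Reactants: 31 8-[4-hydroxy-6-isopropoxy-2-methoxy-3-methyl-5-(2-methylpropanoyl)benzyl]-5,7-diisopropoxy-2,2,6-trimethylchroman-4-one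
Product: 32 mallopallidol
Conditions: BCl3, CH2Cl2, −78 to 0 °C, quenched as soon as the isopropyl groups are gone; then H2O
Reagents that add atoms: none
Why: Lewis-acid ether cleavage with BCl3 removes secondary alkyl (isopropyl) aryl ethers by ionisation of the alkyl–oxygen bond at or below 0 °C, conditions under which the unchelated C1' methyl ether, which lies para to the new ketone, should be retained if the exposure is kept short, so the three isopropyl groups should fall together and aqueous work-up should release mallopallidol.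

Compound list
1 | 2-methylresorcinol (2-methylbenzene-1,3-diol) | Cc1c(O)cccc1O | starting material
2 | 1,3-diisopropoxy-2-methylbenzene | Cc1c(OC(C)C)cccc1OC(C)C | intermediate
3 | 2-(3,5-diisopropoxy-4-methylphenyl)-4,4,5,5-tetramethyl-1,3,2-dioxaborolane | Cc1c(OC(C)C)cc(cc1OC(C)C)B1OC(C)(C)C(C)(C)O1 | intermediate
4 | 3,5-diisopropoxy-4-methylphenol | Cc1c(OC(C)C)cc(O)cc1OC(C)C | intermediate
5 | 3-methylbut-2-enoic acid | CC(C)=CC(=O)O | starting material
6 | 1-(6-hydroxy-2,4-diisopropoxy-3-methylphenyl)-3-methylbut-2-en-1-one | CC(C)=CC(=O)c1c(O)cc(OC(C)C)c(C)c1OC(C)C | intermediate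
7 | 5,7-diisopropoxy-2,2,6-trimethylchroman-4-one | CC(C)Oc1cc2OC(C)(C)CC(=O)c2c(OC(C)C)c1C | intermediate
8 | 8-bromo-5,7-diisopropoxy-2,2,6-trimethylchroman-4-one | CC(C)Oc1c(Br)c2OC(C)(C)CC(=O)c2c(OC(C)C)c1C | intermediate
9 | (3-ethoxy-3-oxopropyl)zinc bromide | CCOC(=O)CC[Zn]Br | starting material
10 | ethyl 3-(5,7-diisopropoxy-2,2,6-trimethyl-4-oxochroman-8-yl)propanoate | CCOC(=O)CCc1c(OC(C)C)c(C)c(OC(C)C)c2c1OC(C)(C)CC2=O | intermediate
11 | 3-(5,7-diisopropoxy-2,2,6-trimethyl-4-oxochroman-8-yl)propanoic acid | OC(=O)CCc1c(OC(C)C)c(C)c(OC(C)C)c2c1OC(C)(C)CC2=O | intermediate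
12 | trichloroethylene | ClC=C(Cl)Cl | starting material
13 | (E)-1,2-dichloroethenyl isopropyl ether | CC(C)O/C(Cl)=C\Cl | intermediate
14 | lithium isopropoxyacetylide | [Li]C#COC(C)C | intermediate
15 | isopropoxyacetylene (2-(ethynyloxy)propane) | C#COC(C)C | intermediate
16 | 3-(5,7-diisopropoxy-2,2,6-trimethyl-4-oxochroman-8-yl)propanoyl chloride | ClC(=O)CCc1c(OC(C)C)c(C)c(OC(C)C)c2c1OC(C)(C)CC2=O | intermediate
17 | 3-(5,7-diisopropoxy-2,2,6-trimethyl-4-oxochroman-8-yl)prop-1-en-1-one (alkylketene) | O=C=CCc1c(OC(C)C)c(C)c(OC(C)C)c2c1OC(C)(C)CC2=O | intermediate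
18 | racemic 5,7-diisopropoxy-8-[(2-isopropoxy-4-oxocyclobut-2-en-1-yl)methyl]-2,2,6-trimethylchroman-4-one | CC(C)OC1=CC(=O)C1Cc1c(OC(C)C)c(C)c(OC(C)C)c2c1OC(C)(C)CC2=O | intermediate
19 | propyne | CC#C | starting material
20 | prop-1-yn-1-yllithium | CC#C[Li] | intermediate
21 | lithium prop-1-yn-1-olate | CC#CO[Li] | intermediate
22 | triisopropyl(prop-1-yn-1-yloxy)silane | CC#CO[Si](C(C)C)(C(C)C)C(C)C | intermediate
23 | (3Z)-5-(5,7-diisopropoxy-2,2,6-trimethyl-4-oxochroman-8-yl)-3-isopropoxypenta-1,3-dien-1-one | O=C=C/C(OC(C)C)=C/Cc1c(OC(C)C)c(C)c(OC(C)C)c2c1OC(C)(C)CC2=O | intermediate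
24 | racemic 4-[(1Z)-3-(5,7-diisopropoxy-2,2,6-trimethyl-4-oxochroman-8-yl)-1-isopropoxyprop-1-en-1-yl]-2-methyl-3-(triisopropylsilyloxy)cyclobut-2-en-1-one | CC1=C(O[Si](C(C)C)(C(C)C)C(C)C)C(C1=O)/C(OC(C)C)=C/Cc1c(OC(C)C)c(C)c(OC(C)C)c2c1OC(C)(C)CC2=O | intermediate
25 | (3E,5Z)-7-(5,7-diisopropoxy-2,2,6-trimethyl-4-oxochroman-8-yl)-5-isopropoxy-2-methyl-3-(triisopropylsilyloxy)hepta-1,3,5-trien-1-one | O=C=C(C)/C(O[Si](C(C)C)(C(C)C)C(C)C)=C\C(OC(C)C)=C\Cc1c(OC(C)C)c(C)c(OC(C)C)c2c1OC(C)(C)CC2=O | intermediate
26 | racemic 6-[(5,7-diisopropoxy-2,2,6-trimethyl-4-oxochroman-8-yl)methyl]-5-isopropoxy-2-methyl-3-(triisopropylsilyloxy)cyclohexa-2,4-dien-1-one | CC1=C(O[Si](C(C)C)(C(C)C)C(C)C)C=C(OC(C)C)C(Cc2c(OC(C)C)c(C)c(OC(C)C)c3c2OC(C)(C)CC3=O)C1=O | intermediate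
27 | 8-[2-hydroxy-6-isopropoxy-3-methyl-4-(triisopropylsilyloxy)benzyl]-5,7-diisopropoxy-2,2,6-trimethylchroman-4-one | Cc1c(O)c(Cc2c(OC(C)C)c(C)c(OC(C)C)c3c2OC(C)(C)CC3=O)c(OC(C)C)cc1O[Si](C(C)C)(C(C)C)C(C)C | intermediate
28 | 5,7-diisopropoxy-8-[6-isopropoxy-2-methoxy-3-methyl-4-(triisopropylsilyloxy)benzyl]-2,2,6-trimethylchroman-4-one | COc1c(C)c(O[Si](C(C)C)(C(C)C)C(C)C)cc(OC(C)C)c1Cc1c(OC(C)C)c(C)c(OC(C)C)c2c1OC(C)(C)CC2=O | intermediate
29 | 8-(4-hydroxy-6-isopropoxy-2-methoxy-3-methylbenzyl)-5,7-diisopropoxy-2,2,6-trimethylchroman-4-one | COc1c(C)c(O)cc(OC(C)C)c1Cc1c(OC(C)C)c(C)c(OC(C)C)c2c1OC(C)(C)CC2=O | intermediate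
30 | isobutyryl chloride (2-methylpropanoyl chloride) | CC(C)C(=O)Cl | starting material
31 | 8-[4-hydroxy-6-isopropoxy-2-methoxy-3-methyl-5-(2-methylpropanoyl)benzyl]-5,7-diisopropoxy-2,2,6-trimethylchroman-4-one | COc1c(C)c(O)c(C(=O)C(C)C)c(OC(C)C)c1Cc1c(OC(C)C)c(C)c(OC(C)C)c2c1OC(C)(C)CC2=O | intermediate
32 | mallopallidol, 8-[4,6-dihydroxy-2-methoxy-3-methyl-5-(2-methylpropanoyl)benzyl]-5,7-dihydroxy-2,2,6-trimethylchroman-4-one | COc1c(C)c(O)c(C(=O)C(C)C)c(O)c1Cc1c(O)c(C)c(O)c2c1OC(C)(C)CC2=O | target

Total step count: 14.
Longest linear sequence: 12 steps (steps 1–6, 8 and 10–14); steps 7 and 9 are side branches.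

Steps most likely to fail

Step 10 (key step). The vinylogous-ester cyclobutenone may open too slowly, so that at the temperature then required the vinylketene is consumed by dimerisation or by acylating the product phenol before the alkyne captures it. The fallback makes the methylene bridge by a Mannich base and ortho-quinone methide coupling with a preformed ring A. It sets out from 7: BCl3 (CH2Cl2, 0 °C) should remove both isopropyl groups to give 5,7-dihydroxy-2,2,6-trimethylchroman-4-one F1, and dimethylmethyleneiminium iodide should aminomethylate its only free ring carbon to give the Mannich base 8-[(dimethylamino)methyl]-5,7-dihydroxy-2,2,6-trimethylchroman-4-one F2. In parallel, Friedel–Crafts acylation of commercial 2-methylphloroglucinol with 30 (AlCl3) should give 1-(2,4,6-trihydroxy-3-methylphenyl)-2-methylpropan-1-one F3, whose unchelated hydroxyl para to the ketone is methylated (Me2SO4, K2CO3, acetone) to 1-(2,6-dihydroxy-4-methoxy-3-methylphenyl)-2-methylpropan-1-one F4. Heating F2 with F4 in dioxane should expel dimethylamine to give the ortho-quinone methide 5-hydroxy-2,2,6-trimethyl-8-methylidenechromane-4,7-dione F5, which the single unsubstituted ring carbon of F4 captures. The fallback comes back to the route at 32.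

Step 8. The monoalkylketene may dimerise or oligomerise under amine catalysis faster than it adds to the ynol ether. The fallback generates the same ketene without amine by a Wolff rearrangement. It sets out from 8: Negishi coupling with BrZnCH2CO2t-Bu (Pd(OAc)2, SPhos) should give tert-butyl 2-(5,7-diisopropoxy-2,2,6-trimethyl-4-oxochroman-8-yl)acetate F6, and trifluoroacetic acid should free 2-(5,7-diisopropoxy-2,2,6-trimethyl-4-oxochroman-8-yl)acetic acid F7. Oxalyl chloride then gives 2-(5,7-diisopropoxy-2,2,6-trimethyl-4-oxochroman-8-yl)acetyl chloride F8, and diazomethane gives the diazoketone 8-(3-diazo-2-oxopropyl)-5,7-diisopropoxy-2,2,6-trimethylchroman-4-one F9. Irradiation of F9 with near-UV or blue light in the presence of 15 should produce ketene 17 at a low stationary concentration, and its [2+2] cycloaddition brings the route back at 18.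

Step 13. Acylation may take place at the phenol oxygen, or by ipso attack at C6' with loss of the benzylic unit, instead of at the crowded C4'. The fallback places the acyl group on oxygen on purpose and then moves it. It sets out from 29: 30 with Et3N and catalytic 4-(dimethylamino)pyridine should give the aryl ester 4-[(5,7-diisopropoxy-2,2,6-trimethyl-4-oxochroman-8-yl)methyl]-5-isopropoxy-3-methoxy-2-methylphenyl 2-methylpropanoate F10. A Fries rearrangement (TiCl4, CH2Cl2) should then shift the acyl group to C4', the only free ortho position, and the route is rejoined at 31.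

Further compounds
F1 | step 10 | 5,7-dihydroxy-2,2,6-trimethylchroman-4-one | CC1(C)CC(=O)c2c(O)c(C)c(O)cc2O1
F2 | step 10 | 8-[(dimethylamino)methyl]-5,7-dihydroxy-2,2,6-trimethylchroman-4-one | CN(C)Cc1c(O)c(C)c(O)c2c1OC(C)(C)CC2=O
F3 | step 10 | 1-(2,4,6-trihydroxy-3-methylphenyl)-2-methylpropan-1-one | CC(C)C(=O)c1c(O)cc(O)c(C)c1O
F4 | step 10 | 1-(2,6-dihydroxy-4-methoxy-3-methylphenyl)-2-methylpropan-1-one | COc1cc(O)c(C(=O)C(C)C)c(O)c1C
F5 | step 10 | 5-hydroxy-2,2,6-trimethyl-8-methylidenechromane-4,7-dione | C=C1C(=O)C(C)=C(O)C2=C1OC(C)(C)CC2=O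
F6 | step 8 | tert-butyl 2-(5,7-diisopropoxy-2,2,6-trimethyl-4-oxochroman-8-yl)acetate | CC(C)(C)OC(=O)Cc1c(OC(C)C)c(C)c(OC(C)C)c2c1OC(C)(C)CC2=O
F7 | step 8 | 2-(5,7-diisopropoxy-2,2,6-trimethyl-4-oxochroman-8-yl)acetic acid | OC(=O)Cc1c(OC(C)C)c(C)c(OC(C)C)c2c1OC(C)(C)CC2=O
F8 | step 8 | 2-(5,7-diisopropoxy-2,2,6-trimethyl-4-oxochroman-8-yl)acetyl chloride | ClC(=O)Cc1c(OC(C)C)c(C)c(OC(C)C)c2c1OC(C)(C)CC2=O
F9 | step 8 | 8-(3-diazo-2-oxopropyl)-5,7-diisopropoxy-2,2,6-trimethylchroman-4-one | [N-]=[N+]=CC(=O)Cc1c(OC(C)C)c(C)c(OC(C)C)c2c1OC(C)(C)CC2=O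
F10 | step 13 | 4-[(5,7-diisopropoxy-2,2,6-trimethyl-4-oxochroman-8-yl)methyl]-5-isopropoxy-3-methoxy-2-methylphenyl 2-methylpropanoate | COc1c(C)c(OC(=O)C(C)C)cc(OC(C)C)c1Cc1c(OC(C)C)c(C)c(OC(C)C)c2c1OC(C)(C)CC2=O
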